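The route rests on reading C1(=O)–C10(Me)(O)–C9H2–C8H–O, the ketone and quaternary carbon of the furanone ring (O, C3, C2, C1, C10) plus the lactone carbinol, as a γ-butyrolactone in disguise. The L-glutamic acid lactone supplies C7–C10 and C1. After trans-selective α-bromination, the dienolate of 3-methylbut-3-en-2-one attacks the carbonyl of this bromolactone precursor and the diketonate oxygen displaces the tertiary bromide. One operation joins the fragments, forges C1–C2 and O–C10, sets C10 by inversion and frees O8 for the methylene lactone. Butenolide Barbier allylation, an inverting Mitsunobu esterification and ring-closing metathesis at C4=C5 complete the bridged ten-membered ring.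

Key step: step 3

Remark: atoms carry germacranolide numbers (C1 furanone ketone, C2 =CH, C3 O-bearing sp2 carbon, C4=C5 ring alkene, C6 ester carbinol, C7, C8 lactone carbinol, C9 CH2, C10 quaternary carbon, C11–C13 methylene lactone); (S)-γ-trityloxymethyl-γ-butyrolactone 1 is assumed to be purchasable.

Step 1
Reactants: 1 (S)-5-[(trityloxy)methyl]dihydrofuran-2(3H)-one
Product: 2 (3R,5S)-3-methyl-5-[(trityloxy)methyl]dihydrofuran-2(3H)-one
Conditions: LiN(i-Pr)2, THF, −78 °C; MeI, −78 → −40 °C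
Reagents that add atoms: iodomethane CI
Why: Lactone enolate alkylation, in which methyl iodide should enter anti to the bulky trityloxymethyl group (trans product); this centre is planarized again in step 2, so any cis isomer converges.

Step 2
Reactants: 2 (3R,5S)-3-methyl-5-[(trityloxy)methyl]dihydrofuran-2(3H)-one
Product: 3 (3R,5S)-3-bromo-3-methyl-5-[(trityloxy)methyl]dihydrofuran-2(3H)-one
Conditions: LiN(i-Pr)2, THF, −78 °C; BrCl2C–CCl2Br, −78 °C
Reagents that add atoms: 1,2-dibromo-1,1,2,2-tetrachloroethane BrC(Cl)(Cl)C(Cl)(Cl)Br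
Why: Electrophilic bromination of the tetrasubstituted lactone enolate, with bromine delivered to the face anti to the C8 trityloxymethyl group (the 1,3-induction known for the second alkylation of this lactone), so that Br is trans and methyl cis to the side chain at the future C10.

Step 3
Reactants: 3 (3R,5S)-3-bromo-3-methyl-5-[(trityloxy)methyl]dihydrofuran-2(3H)-one; 4 3-methylbut-3-en-2-one
Product: 7 (2S)-2-[(2S)-2-hydroxy-3-(trityloxy)propyl]-2-methyl-5-(prop-1-en-2-yl)furan-3(2H)-one, via lithium dienolate 5 (not isolated), via bromo diketone 6 (not isolated)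
Conditions: 4 (2.3 equiv), LiN(i-Pr)2 (2.2 equiv), THF, −78 °C; add 3, −78 → −20 °C; DMPU, → rt; aq. NH4Cl
Reagents that add atoms: none
Why: The cross-conjugated lithium dienolate 5 attacks the lactone carbonyl of 3 (Claisen-type C-acylation; the lactone has no α-hydrogen and its carbonyl is activated by the α-bromine), the lactolate opens to the lithium diketonate of 6, and the enolate oxygen on C3 then displaces the tertiary bromide at C10. The closest known reaction type is the one-pot synthesis of 3(2H)-furanones from enolates or 1,3-dicarbonyl dianions and α-halo acyl electrophiles, by C-acylation and O-alkylation of the resulting 4-halo-1,3-diketone. The furanone ring closes by a 5-exo-tet O-alkylation in which the enolate double bond C2=C3 lies inside the new ring. C10 is set by inversion: backside attack needs the C–Br bond in the plane of the chelated diketonate, so the 3R bromide should give the 10S ether, while C8 is untouched. The step needs C- over O-acylation, carbonyl addition over E2 loss of HBr, and SN2 over ionization to an oxyallyl cation or Favorskii closure. The lithium counter-ion, the low addition temperature and the in-plane, non-ionizing alignment of the C–Br bond are meant to secure these; the trityl ether is inert.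

Step 4
Reactants: 7 (2S)-2-[(2S)-2-hydroxy-3-(trityloxy)propyl]-2-methyl-5-(prop-1-en-2-yl)furan-3(2H)-one; 8 2-(diethoxyphosphoryl)acetic acid
Product: 9 (2S)-1-[(2S)-2-methyl-3-oxo-5-(prop-1-en-2-yl)-2,3-dihydrofuran-2-yl]-3-(trityloxy)propan-2-yl 2-(diethoxyphosphoryl)acetate
Conditions: DCC, DMAP (cat.), CH2Cl2, 0 °C → rt
Reagents that add atoms: none
Why: Steglich esterification of the only free (secondary, C8) hydroxyl places the C11–C12 unit on O8 without touching a stereocentre.

Step 5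
Reactants: 9 (2S)-1-[(2S)-2-methyl-3-oxo-5-(prop-1-en-2-yl)-2,3-dihydrofuran-2-yl]-3-(trityloxy)propan-2-yl 2-(diethoxyphosphoryl)acetate
Product: 10 (2S)-1-hydroxy-3-[(2S)-2-methyl-3-oxo-5-(prop-1-en-2-yl)-2,3-dihydrofuran-2-yl]propan-2-yl 2-(diethoxyphosphoryl)acetate
Conditions: AcOH/H2O 4:1, 40 °C
Reagents that add atoms: none
Why: Acid solvolysis of the trityl ether (SN1 at the trityl carbon) should free the primary C7 hydroxyl under conditions mild enough for the phosphonoacetate and the vinylogous ester of the furanone.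

Step 6
Reactants: 10 (2S)-1-hydroxy-3-[(2S)-2-methyl-3-oxo-5-(prop-1-en-2-yl)-2,3-dihydrofuran-2-yl]propan-2-yl 2-(diethoxyphosphoryl)acetate
Product: 12 (2S)-2-methyl-2-{[(2S)-5-oxo-2,5-dihydrofuran-2-yl]methyl}-5-(prop-1-en-2-yl)furan-3(2H)-one, via aldehyde 11 (not isolated)
Conditions: Dess–Martin periodinane, NaHCO3, CH2Cl2, 0 °C → rt; then LiCl, i-Pr2NEt, MeCN, rt
Reagents that add atoms: none
Why: Dess–Martin oxidation to the C7 aldehyde followed by an intramolecular Horner–Wadsworth–Emmons reaction (Masamune–Roush conditions) should close the butenolide C7=C11 faster than the weak amine base can epimerize C8.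

Step 7
Reactants: 12 (2S)-2-methyl-2-{[(2S)-5-oxo-2,5-dihydrofuran-2-yl]methyl}-5-(prop-1-en-2-yl)furan-3(2H)-one
Product: 13 (2S)-2-{[(2S)-4-(hydroxymethyl)-5-oxo-2,5-dihydrofuran-2-yl]methyl}-2-methyl-5-(prop-1-en-2-yl)furan-3(2H)-one
Conditions: 37% aq. HCHO, imidazole, THF/H2O, rt
Reagents that add atoms: formaldehyde C=O
Why: Morita–Baylis–Hillman hydroxymethylation, in which imidazole adds reversibly to C7 of the butenolide, the enolate is trapped at C11 by formaldehyde and loss of the catalyst restores C7=C11; no stereocentre is formed and C8 is not enolized by this weak base.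

Step 8
Reactants: 13 (2S)-2-{[(2S)-4-(hydroxymethyl)-5-oxo-2,5-dihydrofuran-2-yl]methyl}-2-methyl-5-(prop-1-en-2-yl)furan-3(2H)-one
Product: 14 (2S)-2-{[(2S)-4-(bromomethyl)-5-oxo-2,5-dihydrofuran-2-yl]methyl}-2-methyl-5-(prop-1-en-2-yl)furan-3(2H)-one
Conditions: CBr4, PPh3, CH2Cl2, 0 °C
Reagents that add atoms: carbon tetrabromide BrC(Br)(Br)Br
Why: Appel bromination of the primary allylic alcohol under neutral conditions gives the C13 bromide needed for allylmetal formation.

Step 9
Reactants: 14 (2S)-2-{[(2S)-4-(bromomethyl)-5-oxo-2,5-dihydrofuran-2-yl]methyl}-2-methyl-5-(prop-1-en-2-yl)furan-3(2H)-one; 15 acrolein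
Product: 17 (2S)-2-{[(2S,3S)-3-[(1R)-1-hydroxyprop-2-en-1-yl]-4-methylidene-5-oxooxolan-2-yl]methyl}-2-methyl-5-(prop-1-en-2-yl)furan-3(2H)-one, via allylzinc bromide 16 (not isolated)
Conditions: Zn dust, 15 (3 equiv), THF/sat. aq. NH4Cl 1:1, 0 °C → rt
Reagents that add atoms: none
Why: Barbier allylation, in which the butenolide allylzinc reacts through its γ-carbon C7 anti to the C8 side chain (trans-lactone) in a chair Zimmerman–Traxler transition state with the aldehyde vinyl group equatorial; this unveils the α-methylene lactone and should give C6 as R, the epimer that step 13 inverts.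

Step 10
Reactants: 18 angelic acid, (Z)-2-methylbut-2-enoic acid
Product: 19 (Z)-2-methylbut-2-en-1-ol
Conditions: LiAlH4, Et2O, 0 °C → rt
Reagents that add atoms: none
Why: Hydride reduction of the carboxylic acid gives the allylic alcohol with the Z alkene unchanged.

Step 11
Reactants: 19 (Z)-2-methylbut-2-en-1-ol
Product: 20 [(2R,3S)-2,3-dimethyloxiran-2-yl]methanol
Conditions: Ti(Oi-Pr)4 (10 mol %), D-(−)-diethyl tartrate (12 mol %), t-BuOOH, 4 Å MS, CH2Cl2, −20 °C
Reagents that add atoms: tert-butyl hydroperoxide CC(C)(C)OO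
Why: Sharpless asymmetric epoxidation, in which the D-(−)-tartrate titanium complex delivers oxygen to the alkene face that gives the 2R,3S epoxy alcohol, the two methyl groups staying trans as in the Z alkene.

Step 12
Reactants: 20 [(2R,3S)-2,3-dimethyloxiran-2-yl]methanol
Product: 21 (2S,3S)-2,3-dimethyloxirane-2-carboxylic acid
Conditions: RuCl3·xH2O (cat.), NaIO4, CCl4/MeCN/H2O, 0 °C → rt
Reagents that add atoms: sodium periodate [Na+].[O-]I(=O)(=O)=O; water O
Why: Ruthenium tetroxide oxidation of the primary alcohol to the acid leaves the epoxide and both stereocentres intact (the descriptor at C2 changes from R to S only through the priority rules).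

Step 13
Reactants: 17 (2S)-2-{[(2S,3S)-3-[(1R)-1-hydroxyprop-2-en-1-yl]-4-methylidene-5-oxooxolan-2-yl]methyl}-2-methyl-5-(prop-1-en-2-yl)furan-3(2H)-one; 21 (2S,3S)-2,3-dimethyloxirane-2-carboxylic acid
Product: 22 (1S)-1-[(2S,3R)-2-{[(2S)-2-methyl-3-oxo-5-(prop-1-en-2-yl)-2,3-dihydrofuran-2-yl]methyl}-4-methylidene-5-oxooxolan-3-yl]prop-2-en-1-yl (2S,3S)-2,3-dimethyloxirane-2-carboxylate
Conditions: PPh3, DIAD, THF, 0 °C → rt
Reagents that add atoms: none
Why: Mitsunobu esterification, in which the carboxylate displaces the C6 alkoxyphosphonium by SN2 and inverts C6 from R to S, so that the epoxyangelate is installed with the configuration of the target in the same step.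

Step 14
Reactants: 22 (1S)-1-[(2S,3R)-2-{[(2S)-2-methyl-3-oxo-5-(prop-1-en-2-yl)-2,3-dihydrofuran-2-yl]methyl}-4-methylidene-5-oxooxolan-3-yl]prop-2-en-1-yl (2S,3S)-2,3-dimethyloxirane-2-carboxylate
Product: 23 CNP0258430.1, (4Z,6S,7R,8S,10S)-6-[(2S,3S)-2,3-dimethyloxirane-2-carbonyloxy]-3,10-epoxy-1-oxogermacra-2,4,11(13)-trien-12,8-olide
Conditions: second-generation Hoveyda–Grubbs catalyst RuCl2(H2IMes)(=CH-C6H4-2-Oi-Pr) (15 mol %), toluene (1 mM), 90 °C
Reagents that add atoms: none
Why: Ring-closing metathesis between the C6 vinyl group and the isopropenyl group on C3 (loss of ethene) forms the trisubstituted C4=C5 bond, its Z geometry being imposed by the furanone-bridged ten-membered ring, while the electron-poor 1,1-disubstituted methylene lactone should stay out of the catalytic cycle.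

Compound list
1 | (S)-5-[(trityloxy)methyl]dihydrofuran-2(3H)-one | O=C1CC[C@@H](COC(c2ccccc2)(c2ccccc2)c2ccccc2)O1 | starting material
2 | (3R,5S)-3-methyl-5-[(trityloxy)methyl]dihydrofuran-2(3H)-one | C[C@@H]1C[C@@H](COC(c2ccccc2)(c2ccccc2)c2ccccc2)OC1=O | intermediate
3 | (3R,5S)-3-bromo-3-methyl-5-[(trityloxy)methyl]dihydrofuran-2(3H)-one | C[C@@]1(Br)C[C@@H](COC(c2ccccc2)(c2ccccc2)c2ccccc2)OC1=O | intermediate
4 | 3-methylbut-3-en-2-one | CC(=O)C(C)=C | starting material
5 | lithium 3-methylbuta-1,3-dien-2-olate | [Li+].[O-]C(=C)C(C)=C | intermediate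
6 | (6R,8S)-6-bromo-8-hydroxy-2,6-dimethyl-9-(trityloxy)non-1-ene-3,5-dione (present as its lithium salt) | CC(=C)C(=O)CC(=O)[C@](C)(Br)C[C@H](O)COC(c1ccccc1)(c1ccccc1)c1ccccc1 | intermediate
7 | (2S)-2-[(2S)-2-hydroxy-3-(trityloxy)propyl]-2-methyl-5-(prop-1-en-2-yl)furan-3(2H)-one | CC(=C)C1=CC(=O)[C@](C)(C[C@H](O)COC(c2ccccc2)(c2ccccc2)c2ccccc2)O1 | intermediate
8 | 2-(diethoxyphosphoryl)acetic acid | CCOP(=O)(CC(=O)O)OCC | starting material
9 | (2S)-1-[(2S)-2-methyl-3-oxo-5-(prop-1-en-2-yl)-2,3-dihydrofuran-2-yl]-3-(trityloxy)propan-2-yl 2-(diethoxyphosphoryl)acetate | CC(=C)C1=CC(=O)[C@](C)(C[C@H](OC(=O)CP(=O)(OCC)OCC)COC(c2ccccc2)(c2ccccc2)c2ccccc2)O1 | intermediate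
10 | (2S)-1-hydroxy-3-[(2S)-2-methyl-3-oxo-5-(prop-1-en-2-yl)-2,3-dihydrofuran-2-yl]propan-2-yl 2-(diethoxyphosphoryl)acetate | CC(=C)C1=CC(=O)[C@](C)(C[C@H](OC(=O)CP(=O)(OCC)OCC)CO)O1 | intermediate
11 | (2S)-1-[(2S)-2-methyl-3-oxo-5-(prop-1-en-2-yl)-2,3-dihydrofuran-2-yl]-3-oxopropan-2-yl 2-(diethoxyphosphoryl)acetate | CC(=C)C1=CC(=O)[C@](C)(C[C@H](OC(=O)CP(=O)(OCC)OCC)C=O)O1 | intermediate
12 | (2S)-2-methyl-2-{[(2S)-5-oxo-2,5-dihydrofuran-2-yl]methyl}-5-(prop-1-en-2-yl)furan-3(2H)-one | CC(=C)C1=CC(=O)[C@](C)(C[C@H]2C=CC(=O)O2)O1 | intermediate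
13 | (2S)-2-{[(2S)-4-(hydroxymethyl)-5-oxo-2,5-dihydrofuran-2-yl]methyl}-2-methyl-5-(prop-1-en-2-yl)furan-3(2H)-one | CC(=C)C1=CC(=O)[C@](C)(C[C@H]2C=C(CO)C(=O)O2)O1 | intermediate
14 | (2S)-2-{[(2S)-4-(bromomethyl)-5-oxo-2,5-dihydrofuran-2-yl]methyl}-2-methyl-5-(prop-1-en-2-yl)furan-3(2H)-one | CC(=C)C1=CC(=O)[C@](C)(C[C@H]2C=C(CBr)C(=O)O2)O1 | intermediate
15 | acrolein | C=CC=O | starting material
16 | bromo{[(5S)-5-{[(2S)-2-methyl-3-oxo-5-(prop-1-en-2-yl)-2,3-dihydrofuran-2-yl]methyl}-2-oxo-2,5-dihydrofuran-3-yl]methyl}zinc | CC(=C)C1=CC(=O)[C@](C)(C[C@H]2C=C(C[Zn]Br)C(=O)O2)O1 | intermediate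
17 | (2S)-2-{[(2S,3S)-3-[(1R)-1-hydroxyprop-2-en-1-yl]-4-methylidene-5-oxooxolan-2-yl]methyl}-2-methyl-5-(prop-1-en-2-yl)furan-3(2H)-one | C=C[C@@H](O)[C@@H]1C(=C)C(=O)O[C@H]1C[C@]1(C)OC(C(C)=C)=CC1=O | intermediate
18 | angelic acid, (Z)-2-methylbut-2-enoic acid | C/C=C(/C)C(=O)O | starting material
19 | (Z)-2-methylbut-2-en-1-ol | C/C=C(/C)CO | intermediate
20 | [(2R,3S)-2,3-dimethyloxiran-2-yl]methanol | C[C@@H]1O[C@]1(C)CO | intermediate
21 | (2S,3S)-2,3-dimethyloxirane-2-carboxylic acid | C[C@@H]1O[C@]1(C)C(=O)O | intermediate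
22 | (1S)-1-[(2S,3R)-2-{[(2S)-2-methyl-3-oxo-5-(prop-1-en-2-yl)-2,3-dihydrofuran-2-yl]methyl}-4-methylidene-5-oxooxolan-3-yl]prop-2-en-1-yl (2S,3S)-2,3-dimethyloxirane-2-carboxylate | C=C[C@H](OC(=O)[C@@]1(C)O[C@H]1C)[C@@H]1C(=C)C(=O)O[C@H]1C[C@]1(C)OC(C(C)=C)=CC1=O | intermediate
23 | CNP0258430.1 | C=C1C(=O)O[C@H]2C[C@]3(C)OC(=CC3=O)/C(C)=C\[C@H](OC(=O)[C@@]3(C)O[C@H]3C)[C@H]12 | target

Total step count: 14. Longest linear sequence: 11 steps (steps 1–9, 13 and 14; steps 10–12 make the acid side chain).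

Steps most likely to fail

Step 3 (key step). The dienolate may act as a base and remove HBr from 3 instead of adding to the hindered carbonyl, or the lactolate may fail to open. The bromide may also ionize, or close to a cyclopropanone, before the oxygen attacks, so that C10 is not formed with clean inversion. The fallback makes 7 by the classical cyclodehydration route, which closes the ring at C3 instead. From 1, enolate hydroxylation (LiN(i-Pr)2; 2-(phenylsulfonyl)-3-phenyloxaziridine) would give the (3R,5S)-3-hydroxy lactone F1, and silylation (Et3SiCl, imidazole) its triethylsilyl ether F2. Enolate methylation (LiN(i-Pr)2, MeI; methyl anti to the trityloxymethyl group, oxygen cis) would give the (3S,5S)-3-methyl-3-silyloxy lactone F3. Addition of dienolate 5 would open it to the silyloxy diketone F4. Bu4NF/AcOH would release the hydroxy diketone F5, which pyridinium p-toluenesulfonate should cyclodehydrate to 7.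

Step 7. Conjugate addition of the amine catalyst to the lactone may be slow, and the catalyst or formaldehyde may instead engage the cross-conjugated dienone of the isopropenyl furanone. The fallback brings C13 in before the butenolide is closed. From 9, the phosphonate carbanion (NaH, THF) would be alkylated with benzyl chloromethyl ether to the 3-(benzyloxy)-2-phosphonopropanoate F6. Detritylation (aq. AcOH) would give the alcohol F7. Dess–Martin oxidation to the aldehyde F8 and the same intramolecular Horner–Wadsworth–Emmons closure would give the 3-(benzyloxymethyl)butenolide F9. BCl3 (CH2Cl2, −78 °C) would then cleave the benzyl ether and return the route to 13.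

Step 13. The hindered allylic C6 alkoxyphosphonium may be displaced with allylic transposition, may eliminate, or may react too slowly, and the Barbier step before it may give C6 with incomplete selectivity. The fallback sets C6 directly and esterifies with retention. From 14, (Bu3Sn)2 with Pd(PPh3)4 would give the allylstannane F10. Its BF3·OEt2-promoted addition to acrolein 15 (CH2Cl2, −78 °C) runs through an open transition state and should give the syn adduct, the (1S)-alcohol F11, again anti to the C8 side chain. DCC/DMAP esterification with 21 would then give 22.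

Further compounds
F1 | step 3 | (3R,5S)-3-hydroxy-5-[(trityloxy)methyl]dihydrofuran-2(3H)-one | O[C@@H]1C[C@@H](COC(c2ccccc2)(c2ccccc2)c2ccccc2)OC1=O
F2 | step 3 | (3R,5S)-3-[(triethylsilyl)oxy]-5-[(trityloxy)methyl]dihydrofuran-2(3H)-one | CC[Si](CC)(CC)O[C@@H]1C[C@@H](COC(c2ccccc2)(c2ccccc2)c2ccccc2)OC1=O
F3 | step 3 | (3S,5S)-3-methyl-3-[(triethylsilyl)oxy]-5-[(trityloxy)methyl]dihydrofuran-2(3H)-one | C[C@]1(O[Si](CC)(CC)CC)C[C@@H](COC(c2ccccc2)(c2ccccc2)c2ccccc2)OC1=O
F4 | step 3 | (6S,8S)-8-hydroxy-2,6-dimethyl-6-[(triethylsilyl)oxy]-9-(trityloxy)non-1-ene-3,5-dione | CC(=C)C(=O)CC(=O)[C@@](C)(O[Si](CC)(CC)CC)C[C@H](O)COC(c1ccccc1)(c1ccccc1)c1ccccc1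
F5 | step 3 | (6S,8S)-6,8-dihydroxy-2,6-dimethyl-9-(trityloxy)non-1-ene-3,5-dione | CC(=C)C(=O)CC(=O)[C@@](C)(O)C[C@H](O)COC(c1ccccc1)(c1ccccc1)c1ccccc1
F6 | step 7 | (2S)-1-[(2S)-2-methyl-3-oxo-5-(prop-1-en-2-yl)-2,3-dihydrofuran-2-yl]-3-(trityloxy)propan-2-yl 3-(benzyloxy)-2-(diethoxyphosphoryl)propanoate (both epimers at the phosphonate carbon) | CC(=C)C1=CC(=O)[C@](C)(C[C@H](OC(=O)C(COCc2ccccc2)P(=O)(OCC)OCC)COC(c2ccccc2)(c2ccccc2)c2ccccc2)O1
F7 | step 7 | (2S)-1-hydroxy-3-[(2S)-2-methyl-3-oxo-5-(prop-1-en-2-yl)-2,3-dihydrofuran-2-yl]propan-2-yl 3-(benzyloxy)-2-(diethoxyphosphoryl)propanoate | CC(=C)C1=CC(=O)[C@](C)(C[C@H](OC(=O)C(COCc2ccccc2)P(=O)(OCC)OCC)CO)O1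
F8 | step 7 | (2S)-1-[(2S)-2-methyl-3-oxo-5-(prop-1-en-2-yl)-2,3-dihydrofuran-2-yl]-3-oxopropan-2-yl 3-(benzyloxy)-2-(diethoxyphosphoryl)propanoate | CC(=C)C1=CC(=O)[C@](C)(C[C@H](OC(=O)C(COCc2ccccc2)P(=O)(OCC)OCC)C=O)O1
F9 | step 7 | (2S)-2-{[(2S)-4-[(benzyloxy)methyl]-5-oxo-2,5-dihydrofuran-2-yl]methyl}-2-methyl-5-(prop-1-en-2-yl)furan-3(2H)-one | CC(=C)C1=CC(=O)[C@](C)(C[C@H]2C=C(COCc3ccccc3)C(=O)O2)O1
F10 | step 13 | (2S)-2-methyl-2-{[(2S)-5-oxo-4-[(tributylstannyl)methyl]-2,5-dihydrofuran-2-yl]methyl}-5-(prop-1-en-2-yl)furan-3(2H)-one | CC(=C)C1=CC(=O)[C@](C)(C[C@H]2C=C(C[Sn](CCCC)(CCCC)CCCC)C(=O)O2)O1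
F11 | step 13 | (2S)-2-{[(2S,3S)-3-[(1S)-1-hydroxyprop-2-en-1-yl]-4-methylidene-5-oxooxolan-2-yl]methyl}-2-methyl-5-(prop-1-en-2-yl)furan-3(2H)-one | C=C[C@H](O)[C@@H]1C(=C)C(=O)O[C@H]1C[C@]1(C)OC(C(C)=C)=CC1=O
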